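Ring B, the quinone ring of the naphthazarin, is disconnected at C1–C2 and C3–C4. C2, which bears the cyclobutyl carbinol carbon, and C3–H come from the two carbons of a terminal alkyne; the carbonyl carbons C1 and C4, attached to ring A at C8a and C4a, are the acyl carbons of a phthaloylcobalt metallacycle obtained by opening the strained C(O)–C(O) bond of 3,6-dimethoxybenzocyclobutene-1,2-dione. Alkyne insertion followed by reductive elimination forges both bonds and ring B at the quinone oxidation level in one operation, and the twofold symmetry of ring A excludes regioisomers. The alkyne partner is (R)-1-ethynyl-2,2-dimethylcyclobutyl angelate, which already holds the stereocentre and the Z ester.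

Key step: step 7

Assumption: 2,2-dimethylcyclobutan-1-one (1) is taken as a purchasable building block; it is otherwise one keteniminium–ethene [2+2] step from N,N-dimethylisobutyramide.
Remark: the carbinol carbon keeps the descriptor R from 7 through 17 and 18 to 19, because the priority order O > alkynyl or quinonyl carbon > CMe2 > ring CH2 holds throughout; the 1,4-quinone and 5,8-quinone forms of the naphthazarin are tautomers of one compound.
Remark: in the SMILES of the cobalt compounds each donor–cobalt bond is drawn as a single bond with a positive formal charge on the donor atom and the balancing negative charge on cobalt; the complexes are neutral overall.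

Step 1
Reactants: 1 2,2-dimethylcyclobutan-1-one; 2 ethynylmagnesium bromide
Product: 3 rac-1-ethynyl-2,2-dimethylcyclobutan-1-ol
Conditions: HC≡CMgBr (0.5 M in THF, 1.3 equiv), THF, 0 → 20 °C; sat. aq. NH4Cl
Reagents that add atoms: none
Why: Grignard 1,2-addition to the strained, electrophilic cyclobutanone carbonyl, whose only enolisable side is a ring CH2, should be fast and clean, and it creates the carbinol stereocentre without control, as the racemate that step 3 resolves.

Step 2
Reactants: 3 rac-1-ethynyl-2,2-dimethylcyclobutan-1-ol; 4 angelic acid, (Z)-2-methylbut-2-enoic acid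
Product: 6 rac-1-ethynyl-2,2-dimethylcyclobutyl (Z)-2-methylbut-2-enoate, via angelic anhydride 5 (not isolated)
Conditions: 4 (2.6 equiv), DCC (1.3 equiv), CH2Cl2, 0 → 20 °C, filter, concentrate; then 3, LiN(SiMe3)2 (1.05 equiv), THF, −78 °C, add 5, −78 → 0 °C
Reagents that add atoms: none
Why: O-acylation of the pre-formed lithium alkoxide with the symmetrical anhydride (alkoxide acylation) is a stereoconservative way to angelates of hindered alcohols, since no acylpyridinium or ketene intermediate arises through which the Z double bond could isomerise, and one equivalent of base leaves the alkyne C–H untouched.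

Step 3
Reactants: 6 rac-1-ethynyl-2,2-dimethylcyclobutyl (Z)-2-methylbut-2-enoate
Product: 7 (R)-1-ethynyl-2,2-dimethylcyclobutyl (Z)-2-methylbut-2-enoate
Conditions: preparative SFC, amylose tris(3,5-dimethylphenylcarbamate) chiral stationary phase, CO2/i-PrOH, 35 °C, UV detection at 220 nm
Reagents that add atoms: none
Why: Resolution of the racemate by chromatography on a chiral stationary phase selects the (R) enantiomer (to be identified by vibrational circular dichroism against the calculated spectrum) at a quaternary carbinol centre that cannot epimerise afterwards, and the same pass should remove any E (tiglate) ester.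

Step 4
Reactants: 8 2-bromo-1,4-dimethoxybenzene; 9 1,1-dimethoxyethene
Product: 12 3,6-dimethoxybenzocyclobuten-1-one (2,5-dimethoxybicyclo[4.2.0]octa-1,3,5-trien-7-one), via 3,6-dimethoxybenzyne 10 (not isolated), via 2,5,7,7-tetramethoxybicyclo[4.2.0]octa-1,3,5-triene 11 (not isolated)
Conditions: NaNH2 (3 equiv), 9 (3 equiv), THF, reflux; then 1 M aq. HCl, THF, 20 °C
Reagents that add atoms: water, O
Why: Dehydrobromination gives the symmetrical aryne, whose [2+2] cycloaddition with the electron-rich ketene acetal (aryne–ketene acetal cycloaddition) can give only one regioisomer, and mild acid hydrolysis of the ketal, in which water supplies the ketone oxygen, then releases the benzocyclobutenone.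

Step 5
Reactants: 12 3,6-dimethoxybenzocyclobuten-1-one
Product: 14 3,6-dimethoxybenzocyclobutene-1,2-dione, via 8,8-dibromo-2,5-dimethoxybicyclo[4.2.0]octa-1,3,5-trien-7-one 13 (not isolated)
Conditions: NBS (2.2 equiv), (PhCO2)2 (5 mol %), CCl4, reflux; filter, concentrate; then 50% aq. H2SO4, 60 °C
Reagents that add atoms: N-bromosuccinimide, O=C1CCC(=O)N1Br; water, O
Why: Wohl–Ziegler radical bromination should go twice at the only benzylic methylene, which is also α to the ketone, and hydrolysis of the gem-dibromide 13 (the bromine of N-bromosuccinimide stays only in this intermediate, water supplies the new carbonyl oxygen) unmasks the second carbonyl, the standard passage from benzocyclobutenones to benzocyclobutenediones.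

Step 6
Reactants: 14 3,6-dimethoxybenzocyclobutene-1,2-dione
Product: 16 chloro(dimethylglyoxime)(pyridine)(3,6-dimethoxyphthaloyl)cobalt, via chlorobis(triphenylphosphine)(3,6-dimethoxyphthaloyl)cobalt 15 (not isolated)
Conditions: CoCl(PPh3)3 (1.05 equiv), PhCl, 20 → 50 °C, N2; concentrate; then dimethylglyoxime (1.1 equiv), pyridine, 20 °C; precipitate with Et2O/hexane
Reagents that add atoms: CoCl(PPh3)3 chlorotris(triphenylphosphine)cobalt, Cl[Co-3]([P+](c1ccccc1)(c1ccccc1)c1ccccc1)([P+](c1ccccc1)(c1ccccc1)c1ccccc1)[P+](c1ccccc1)(c1ccccc1)c1ccccc1; dimethylglyoxime, CC(=NO)C(C)=NO; pyridine, c1ccncc1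
Why: Oxidative addition of monovalent cobalt into the strained C(O)–C(O) bond (C–C activation driven by strain release) should give the five-membered phthaloyl metallacycle of trivalent cobalt, and ligand substitution of both phosphines by the chelating dioxime and pyridine then gives an air-stable, phosphine-free complex of the type known to transfer its phthaloyl unit to alkynes under mild conditions.

Step 7
Reactants: 16 chloro(dimethylglyoxime)(pyridine)(3,6-dimethoxyphthaloyl)cobalt; 7 (R)-1-ethynyl-2,2-dimethylcyclobutyl (Z)-2-methylbut-2-enoate
Product: 17 (R)-1-(5,8-dimethoxy-1,4-dioxo-1,4-dihydronaphthalen-2-yl)-2,2-dimethylcyclobutyl (Z)-2-methylbut-2-enoate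
Conditions: 16 (1.3 equiv), 7 (1.0 equiv), CoCl2·6H2O (1 equiv), degassed MeCN, 75 °C, N2; then air, silica gel chromatography
Reagents that add atoms: none
Why: Loss of a ligand from the 18-electron trivalent cobalt metallacycle 16, assisted by the mild Lewis acid CoCl2·6H2O, opens a site for the alkyne, which inserts into one Co–acyl bond to give a seven-membered acyl(vinyl)cobalt ring, and C–C reductive elimination then forms the second bond and expels the quinone with monovalent cobalt. The closest known reaction is the naphthoquinone synthesis from phthaloylcobalt dimethylglyoxime complexes and alkynes, terminal ones included. Ring B closes by reductive elimination from that seven-membered cobaltacycle, overall a [4+2]-type annulation of the OC–C8a=C4a–CO unit across the triple bond that makes C1–C2 and C3–C4. No stereocentre is created, and the quaternary carbinol carbon of 7 takes no part and cannot epimerise. Only chemoselectivity is needed, insertion versus decarbonylation of the acyl cobalt and versus reaction at the ester: the chelating N-donor set keeps the complex reactive at 75 °C without silver or other π-acidic cations that could trigger acyloxy migration or cyclobutane ring expansion of the propargylic ester, no free phosphine is present to attack the quinone, and the trisubstituted conjugated angelate alkene is a far poorer ligand than the alkyne. Regiochemistry does not arise because the dimethoxyphthaloyl unit is symmetric, so the alkyne C–H carbon necessarily becomes C3.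

Step 8
Reactants: 17 (R)-1-(5,8-dimethoxy-1,4-dioxo-1,4-dihydronaphthalen-2-yl)-2,2-dimethylcyclobutyl (Z)-2-methylbut-2-enoate
Product: 19 (R)-1-(5,8-dihydroxy-1,4-dioxo-1,4-dihydronaphthalen-2-yl)-2,2-dimethylcyclobutyl (Z)-2-methylbut-2-enoate, via bis-quinone 18 (not isolated)
Conditions: AgO (5 equiv), 6 M HNO3, 1,4-dioxane, 20 °C, 10 min; extract into CH2Cl2; then aq. Na2S2O4, 20 °C, 10 min; air
Reagents that add atoms: water, O
Why: Oxidative demethylation of the p-dimethoxyarene by divalent silver (arene radical cation, ipso attack of water, loss of methanol) should give the labile bis-quinone, which dithionite reduces by two electrons to the naphthazarin without isolation, while the electron-poor angelate alkene and the tertiary ester, whose ionisation is disfavoured next to the quinone, remain spectators.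

Compound list
1 | 2,2-dimethylcyclobutan-1-one | CC1(C)CCC1=O | starting material
2 | ethynylmagnesium bromide, HC≡CMgBr | C#C[Mg]Br | starting material
3 | rac-1-ethynyl-2,2-dimethylcyclobutan-1-ol | CC1(C)CCC1(O)C#C | intermediate
4 | angelic acid, (Z)-2-methylbut-2-enoic acid | C/C=C(/C)C(=O)O | starting material
5 | angelic anhydride, (Z)-2-methylbut-2-enoic anhydride | C/C=C(/C)C(=O)OC(=O)/C(C)=C\C | intermediate
6 | rac-1-ethynyl-2,2-dimethylcyclobutyl (Z)-2-methylbut-2-enoate | C/C=C(/C)C(=O)OC1(C#C)CCC1(C)C | intermediate
7 | (R)-1-ethynyl-2,2-dimethylcyclobutyl (Z)-2-methylbut-2-enoate | C/C=C(/C)C(=O)O[C@]1(C#C)CCC1(C)C | intermediate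
8 | 2-bromo-1,4-dimethoxybenzene | COc1ccc(OC)c(Br)c1 | starting material
9 | 1,1-dimethoxyethene | C=C(OC)OC | starting material
10 | 3,6-dimethoxybenzyne (1,4-dimethoxy-2,3-didehydrobenzene) | COC1=CC=C(OC)C#C1 | intermediate
11 | 2,5,7,7-tetramethoxybicyclo[4.2.0]octa-1,3,5-triene (dimethyl ketal of 12) | COc1ccc(OC)c2c1CC2(OC)OC | intermediate
12 | 3,6-dimethoxybenzocyclobuten-1-one (2,5-dimethoxybicyclo[4.2.0]octa-1,3,5-trien-7-one) | COc1ccc(OC)c2c1CC2=O | intermediate
13 | 8,8-dibromo-2,5-dimethoxybicyclo[4.2.0]octa-1,3,5-trien-7-one | COc1ccc(OC)c2c1C(Br)(Br)C2=O | intermediate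
14 | 3,6-dimethoxybenzocyclobutene-1,2-dione | COc1ccc(OC)c2c1C(=O)C2=O | intermediate
15 | chlorobis(triphenylphosphine)(3,6-dimethoxyphthaloyl)cobalt, CoCl(PPh3)2[C(O)C6H2(OMe)2C(O)], five-membered diacyl metallacycle of trivalent cobalt | COc1ccc(OC)c2c1C(=O)[Co-2](Cl)([P+](c1ccccc1)(c1ccccc1)c1ccccc1)([P+](c1ccccc1)(c1ccccc1)c1ccccc1)C2=O | intermediate
16 | chloro(dimethylglyoxime)(pyridine)(3,6-dimethoxyphthaloyl)cobalt, CoCl(C5H5N)(C4H8N2O2)[C(O)C6H2(OMe)2C(O)], six-coordinate trivalent cobalt with N,N-chelating neutral dioxime | COc1ccc(OC)c2c1C(=O)[Co-3]1(Cl)([n+]3ccccc3)([N+](O)=C(C)C(C)=[N+]1O)C2=O | intermediate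
17 | (R)-1-(5,8-dimethoxy-1,4-dioxo-1,4-dihydronaphthalen-2-yl)-2,2-dimethylcyclobutyl (Z)-2-methylbut-2-enoate | C/C=C(/C)C(=O)O[C@]1(C2=CC(=O)c3c(OC)ccc(OC)c3C2=O)CCC1(C)C | intermediate
18 | (R)-2,2-dimethyl-1-(1,4,5,8-tetraoxo-1,4,5,8-tetrahydronaphthalen-2-yl)cyclobutyl (Z)-2-methylbut-2-enoate | C/C=C(/C)C(=O)O[C@]1(C2=CC(=O)C3=C(C2=O)C(=O)C=CC3=O)CCC1(C)C | intermediate
19 | (R)-1-(5,8-dihydroxy-1,4-dioxo-1,4-dihydronaphthalen-2-yl)-2,2-dimethylcyclobutyl (Z)-2-methylbut-2-enoate | C/C=C(/C)C(=O)O[C@]1(C2=CC(=O)c3c(O)ccc(O)c3C2=O)CCC1(C)C | target

Total step count: 8. Longest linear sequence: 5 steps (1 → 3 → 6 → 7 → 17 → 19, and equally 8 → 12 → 14 → 16 → 17 → 19).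

Steps most likely to fail

Step 7. Insertion may stall at a triple bond flanked by a fully substituted carbon, so that decarbonylation or decomposition of the acyl cobalt takes over. The fallback sets out from 14 and 7 and comes back at 17. Compound 7 is deprotonated at the alkyne terminus with LiN(i-Pr)2 (THF, −78 °C, short contact time) and the lithium acetylide is added to one carbonyl of 14. This should give (R)-1-[(8-hydroxy-2,5-dimethoxy-7-oxobicyclo[4.2.0]octa-1,3,5-trien-8-yl)ethynyl]-2,2-dimethylcyclobutyl (Z)-2-methylbut-2-enoate F1 as both carbinol epimers. Heating F1 in xylene at about 140 °C should open the four-membered ring to an o-quinoid vinylketene that closes onto the alkyne and, after hydrogen transfer from the hydroxyl group, gives quinone 17 (thermal ring expansion of alkynyl hydroxycyclobutenones, Moore-type rearrangement).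

Step 8. Oxidation of the dimethoxy ring, which is deactivated by the two quinone carbonyls, may be incomplete, or the nitric acid medium may hydrolyse or isomerise the angelate. The fallback sets out from 17 and comes back at 19 without a new isolated compound. It is a non-oxidative, chelation-assisted cleavage of the two methyl ethers with BCl3 (CH2Cl2, −78 → 0 °C, aqueous work-up). Each methoxy group sits peri to a quinone carbonyl, the classical case for selective boron trihalide demethylation. The tertiary ester should resist ionisation because its carbocation would be attached to the electron-poor quinone C2.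

Step 2. Acyl transfer to the tertiary alkoxide next to the gem-dimethyl carbon may be slow, and prolonged exposure of the angeloyl donor to base may erode the Z geometry. The fallback sets out from 3 and comes back at 6. Compound 3 is esterified with 2-(diphenoxyphosphoryl)propanoic acid and DCC in CH2Cl2; α-phosphono acids acylate through the ketene and so reach hindered tertiary alcohols. This should give 1-ethynyl-2,2-dimethylcyclobutyl 2-(diphenoxyphosphoryl)propanoate F2. Z-selective Horner–Wadsworth–Emmons olefination of F2 with acetaldehyde (NaH, THF, −78 → 0 °C, diaryl phosphonate variant) then builds the angelate double bond on the ester and returns racemic 6.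

Further compounds
F1 | step 7 | (R)-1-[(8-hydroxy-2,5-dimethoxy-7-oxobicyclo[4.2.0]octa-1,3,5-trien-8-yl)ethynyl]-2,2-dimethylcyclobutyl (Z)-2-methylbut-2-enoate | C/C=C(/C)C(=O)O[C@]1(C#CC2(O)C(=O)c3c(OC)ccc(OC)c32)CCC1(C)C
F0 | step 8 | none | none
F2 | step 2 | 1-ethynyl-2,2-dimethylcyclobutyl 2-(diphenoxyphosphoryl)propanoate | CC(C(=O)OC1(C#C)CCC1(C)C)P(=O)(Oc1ccccc1)Oc1ccccc1
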